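**Retrosynthetic overview**
1. Target 21 ⇐ Pinnick oxidation of aldehyde 20 ⇐ one-pot HCl cascade on epoxy ketal carbinol 17 (ketal/acetal hydrolysis, chloride opening of the α,β-epoxy ketone at Cα, loss of water). The oxirane is a traceless stereo-relay: it fixes the quaternary carbinol and is then erased into the C=C–Cl unit.
2. 17 ⇐ Grignard addition anti to the oxirane of epoxy quinone monoketal 14 ⇐ catalytic asymmetric nucleophilic epoxidation of quinone monoketal 13.
3. 13 ⇐ PhI(OAc)2/MeOH dearomatisation of anilide 11 ⇐ HWE of phosphonoacetanilide 10 with aldehyde 7 (the amide C–N bond exists before the enoyl C=C).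
4. 7 ⇐ lipase desymmetrisation of meso-2,4-dimethylpentane-1,5-diol; both methyl stereocentres come from one meso precursor.
5. Rings: the carbocycle is the benzene ring of 2,5-dimethoxyaniline and is never built; the only ring formed is the oxirane (step 10), opened again in step 12. The usual plan (late amide coupling plus PhI(OAc)2/H2O dearomatisation of a p-alkylphenol, which gives no control at the carbinol) is not used.

The pseudoenantiomer of the phase-transfer catalyst is chosen to give the (1R,6S)-epoxide 14 in step 10; the sense of induction is to be established by one analytical run.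

**Route**

Step 1
Reactants: 1 meso-2,4-dimethylglutaric anhydride
Product: 2 meso-2,4-dimethylpentane-1,5-diol
Conditions: LiAlH4, THF, 0 °C to reflux; Fieser work-up
Reagents that add atoms: none
Why: LiAlH4 reduction of the cyclic anhydride to the diol; the two α-stereocentres are untouched, so the meso (syn-1,3-dimethyl) relationship is carried over.

Step 2
Reactants: 2 meso-2,4-dimethylpentane-1,5-diol
Product: 3 (2S,4R)-5-hydroxy-2,4-dimethylpentyl acetate
Conditions: Amano lipase AK (Pseudomonas fluorescens), vinyl acetate, THF, rt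
Reagents that add atoms: vinyl acetate CC(=O)OC=C
Why: Enzymatic desymmetrisation of a meso diol by lipase transesterification; the enzyme acylates the hydroxymethyl on the S carbon, which sets both methyl stereocentres (typically ≥98% ee) in one operation.

Step 3
Reactants: 3 (2S,4R)-5-hydroxy-2,4-dimethylpentyl acetate
Product: 4 (2S,4R)-2,4-dimethyl-5-oxopentyl acetate
Conditions: TEMPO (10 mol %), PhI(OAc)2, CH2Cl2, rt
Reagents that add atoms: none
Why: TEMPO/oxoammonium oxidation stops at the aldehyde under near-neutral conditions, so the α-methyl stereocentre is not epimerised and the acetate survives.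

Step 4
Reactants: 4 (2S,4R)-2,4-dimethyl-5-oxopentyl acetate
Product: 5 (2S,4R)-2,4,6-trimethylhept-5-en-1-yl acetate
Conditions: i-PrPPh3I, n-BuLi, THF, 0 °C; then 4, −78 °C to 0 °C
Reagents that add atoms: isopropyltriphenylphosphonium iodide CC(C)[P+](c1ccccc1)(c1ccccc1)c1ccccc1.[I-]
Why: Wittig olefination with the non-stabilised isopropylidene ylide is fast at −78 °C, so neither the α-stereocentre nor the acetate suffers; there is no E/Z question because the ylide carbon carries two methyls.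

Step 5
Reactants: 5 (2S,4R)-2,4,6-trimethylhept-5-en-1-yl acetate
Product: 6 (2S,4R)-2,4,6-trimethylhept-5-en-1-ol
Conditions: K2CO3 (cat.), MeOH, rt
Reagents that add atoms: none
Why: Base-catalysed methanolysis (transesterification) frees the primary alcohol without touching the alkene or the stereocentres.

Step 6
Reactants: 6 (2S,4R)-2,4,6-trimethylhept-5-en-1-ol
Product: 7 (2S,4R)-2,4,6-trimethylhept-5-enal
Conditions: TEMPO (10 mol %), PhI(OAc)2, CH2Cl2, rt; used at once
Reagents that add atoms: none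
Why: The same oxoammonium oxidation leaves the trisubstituted alkene alone and gives the α-chiral aldehyde without epimerisation.

Step 7
Reactants: 8 2,5-dimethoxyaniline; 9 2-(diethoxyphosphoryl)acetic acid
Product: 10 diethyl {2-[(2,5-dimethoxyphenyl)amino]-2-oxoethyl}phosphonate
Conditions: EDC·HCl, DMAP (cat.), CH2Cl2, 0 °C to rt
Reagents that add atoms: none
Why: Carbodiimide amide coupling of an electron-rich aniline; the phosphonate is the handle for the later olefination.

Step 8
Reactants: 7 (2S,4R)-2,4,6-trimethylhept-5-enal; 10 diethyl {2-[(2,5-dimethoxyphenyl)amino]-2-oxoethyl}phosphonate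
Product: 11 (2E,4S,6R)-N-(2,5-dimethoxyphenyl)-4,6,8-trimethylnona-2,7-dienamide
Conditions: LiCl, DBU, MeCN, 0 °C to rt
Reagents that add atoms: none
Why: Horner–Wadsworth–Emmons olefination under Masamune–Roush conditions gives the (E)-enamide and is mild enough not to epimerise the α-methyl aldehyde.

Step 9
Reactants: 11 (2E,4S,6R)-N-(2,5-dimethoxyphenyl)-4,6,8-trimethylnona-2,7-dienamide
Product: 13 (2E,4S,6R)-N-(6,6-dimethoxy-3-oxocyclohexa-1,4-dien-1-yl)-4,6,8-trimethylnona-2,7-dienamide, via quinone imine ketal 12 (not isolated)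
Conditions: PhI(OAc)2, MeOH, 0 °C; aq NaHCO3 work-up
Reagents that add atoms: methanol CO; water O
Why: Hypervalent-iodine oxidative dearomatisation of a p-dimethoxy anilide: methanol is captured at the methoxy-bearing carbon ortho to nitrogen and the vinylogous imidate 12 hydrolyses on work-up to the vinylogous-amide ketone; isolated alkenes are not attacked by PhI(OAc)2 without acid activation.

Step 10
Reactants: 13 (2E,4S,6R)-N-(6,6-dimethoxy-3-oxocyclohexa-1,4-dien-1-yl)-4,6,8-trimethylnona-2,7-dienamide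
Product: 14 (2E,4S,6R)-N-[(1R,6S)-2,2-dimethoxy-5-oxo-7-oxabicyclo[4.1.0]hept-3-en-3-yl]-4,6,8-trimethylnona-2,7-dienamide
Conditions: t-BuOOH, aq NaOH, N-benzylcinchoninium or N-benzylcinchonidinium chloride (10 mol %, the one that leads to the (1R,6S)-epoxide), toluene, rt
Reagents that add atoms: tert-butyl hydroperoxide CC(C)(C)OO
Why: Wynberg-type asymmetric phase-transfer Weitz–Scheffer epoxidation: the chiral ammonium/peroxide ion pair attacks one face of the only electrophilic C=C (the N-substituted enone is a deactivated vinylogous amide) and sets both oxirane carbons as (1R,6S); the minor epoxide is a diastereomer and is removed by chromatography.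

Step 11
Reactants: 14 (2E,4S,6R)-N-[(1R,6S)-2,2-dimethoxy-5-oxo-7-oxabicyclo[4.1.0]hept-3-en-3-yl]-4,6,8-trimethylnona-2,7-dienamide; 15 2-(4-bromobutyl)-1,3-dioxolane
Product: 17 (2E,4S,6R)-N-[(1R,5R,6S)-5-[4-(1,3-dioxolan-2-yl)butyl]-5-hydroxy-2,2-dimethoxy-7-oxabicyclo[4.1.0]hept-3-en-3-yl]-4,6,8-trimethylnona-2,7-dienamide, via Grignard reagent 16 (not isolated)
Conditions: 15, Mg, THF; then 14 (0.28 equiv), LaCl3·2LiCl, THF, −78 to −40 °C; aq NH4Cl
Reagents that add atoms: none
Why: Grignard 1,2-addition to the α,β-epoxy ketone (the first equivalent is spent on the amide N–H); the nucleophile comes in anti to the oxirane oxygen, so the new (R)-carbinol has OH syn to the epoxide and the epoxide configuration is relayed to the quaternary carbon by substrate control, while 1,4-addition is blocked by the β-amido group.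

Step 12
Reactants: 17 (2E,4S,6R)-N-[(1R,5R,6S)-5-[4-(1,3-dioxolan-2-yl)butyl]-5-hydroxy-2,2-dimethoxy-7-oxabicyclo[4.1.0]hept-3-en-3-yl]-4,6,8-trimethylnona-2,7-dienamide
Product: 20 (2E,4S,6R)-N-[(3R)-5-chloro-3-hydroxy-6-oxo-3-(5-oxopentyl)cyclohexa-1,4-dien-1-yl]-4,6,8-trimethylnona-2,7-dienamide, via epoxy keto aldehyde 18 (not isolated), via chlorohydrin 19 (not isolated)
Conditions: 2 M aq HCl, LiCl (10 equiv), THF, 0 °C to rt
Reagents that add atoms: hydrogen chloride Cl; water O
Why: Acid hydrolysis of the dimethyl ketal and the dioxolane unmasks α,β-epoxy ketone 18, chloride opens the protonated oxirane by SN2 at the carbon α to the new ketone (the β carbon is neopentyl-like) to give trans-chlorohydrin 19, and acid-catalysed β-elimination of water gives the α-chloro dienone (the HX epoxy ketone to α-halo enone reaction used for 4-chloro-enones from 4,5-epoxy-3-keto steroids); both oxirane stereocentres are erased while the carbinol keeps its R configuration, since a quinol cannot ionise there without forming a phenoxenium ion.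

Step 13
Reactants: 20 (2E,4S,6R)-N-[(3R)-5-chloro-3-hydroxy-6-oxo-3-(5-oxopentyl)cyclohexa-1,4-dien-1-yl]-4,6,8-trimethylnona-2,7-dienamide
Product: 21 5-[(1R)-3-chloro-1-hydroxy-4-oxo-5-{[(2E,4S,6R)-4,6,8-trimethylnona-2,7-dienoyl]amino}cyclohexa-2,5-dien-1-yl]pentanoic acid
Conditions: NaClO2, NaH2PO4, 2-methyl-2-butene (20 equiv), t-BuOH/H2O, 0 °C to rt
Reagents that add atoms: sodium chlorite [Na+].[O-]Cl=O
Why: Pinnick oxidation converts only the aldehyde to the acid; excess 2-methyl-2-butene scavenges HOCl and protects the trisubstituted alkene, and the tertiary alcohol, chloro enone and enamide are inert.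

**Compound list**
1 | meso-2,4-dimethylglutaric anhydride [(3R,5S)-3,5-dimethyloxane-2,6-dione] | C[C@@H]1C[C@H](C)C(=O)OC1=O | starting material
2 | meso-2,4-dimethylpentane-1,5-diol | OC[C@H](C)C[C@H](C)CO | intermediate
3 | (2S,4R)-5-hydroxy-2,4-dimethylpentyl acetate | OC[C@H](C)C[C@H](C)COC(C)=O | intermediate
4 | (2S,4R)-2,4-dimethyl-5-oxopentyl acetate | O=C[C@H](C)C[C@H](C)COC(C)=O | intermediate
5 | (2S,4R)-2,4,6-trimethylhept-5-en-1-yl acetate | CC(C)=C[C@H](C)C[C@H](C)COC(C)=O | intermediate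
6 | (2S,4R)-2,4,6-trimethylhept-5-en-1-ol | CC(C)=C[C@H](C)C[C@H](C)CO | intermediate
7 | (2S,4R)-2,4,6-trimethylhept-5-enal | CC(C)=C[C@H](C)C[C@H](C)C=O | intermediate
8 | 2,5-dimethoxyaniline | COc1ccc(OC)c(N)c1 | starting material
9 | 2-(diethoxyphosphoryl)acetic acid | CCOP(=O)(OCC)CC(=O)O | starting material
10 | diethyl {2-[(2,5-dimethoxyphenyl)amino]-2-oxoethyl}phosphonate | CCOP(=O)(OCC)CC(=O)Nc1cc(OC)ccc1OC | intermediate
11 | (2E,4S,6R)-N-(2,5-dimethoxyphenyl)-4,6,8-trimethylnona-2,7-dienamide | CC(C)=C[C@H](C)C[C@H](C)/C=C/C(=O)Nc1cc(OC)ccc1OC | intermediate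
12 | (2E,4S,6R)-N-(3,6,6-trimethoxycyclohexa-2,4-dien-1-ylidene)-4,6,8-trimethylnona-2,7-dienamide | CC(C)=C[C@H](C)C[C@H](C)/C=C/C(=O)N=C1C=C(OC)C=CC1(OC)OC | intermediate
13 | (2E,4S,6R)-N-(6,6-dimethoxy-3-oxocyclohexa-1,4-dien-1-yl)-4,6,8-trimethylnona-2,7-dienamide | CC(C)=C[C@H](C)C[C@H](C)/C=C/C(=O)NC1=CC(=O)C=CC1(OC)OC | intermediate
14 | (2E,4S,6R)-N-[(1R,6S)-2,2-dimethoxy-5-oxo-7-oxabicyclo[4.1.0]hept-3-en-3-yl]-4,6,8-trimethylnona-2,7-dienamide | CC(C)=C[C@H](C)C[C@H](C)/C=C/C(=O)NC1=CC(=O)[C@H]2O[C@H]2C1(OC)OC | intermediate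
15 | 2-(4-bromobutyl)-1,3-dioxolane | BrCCCCC1OCCO1 | starting material
16 | [4-(1,3-dioxolan-2-yl)butyl]magnesium bromide | Br[Mg]CCCCC1OCCO1 | intermediate
17 | (2E,4S,6R)-N-[(1R,5R,6S)-5-[4-(1,3-dioxolan-2-yl)butyl]-5-hydroxy-2,2-dimethoxy-7-oxabicyclo[4.1.0]hept-3-en-3-yl]-4,6,8-trimethylnona-2,7-dienamide | CC(C)=C[C@H](C)C[C@H](C)/C=C/C(=O)NC1=C[C@](O)(CCCCC3OCCO3)[C@H]2O[C@H]2C1(OC)OC | intermediate
18 | (2E,4S,6R)-N-[(1R,5R,6S)-5-hydroxy-2-oxo-5-(5-oxopentyl)-7-oxabicyclo[4.1.0]hept-3-en-3-yl]-4,6,8-trimethylnona-2,7-dienamide | CC(C)=C[C@H](C)C[C@H](C)/C=C/C(=O)NC1=C[C@](O)(CCCCC=O)[C@H]2O[C@H]2C1=O | intermediate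
19 | (2E,4S,6R)-N-[(3R,4R,5S)-5-chloro-3,4-dihydroxy-6-oxo-3-(5-oxopentyl)cyclohex-1-en-1-yl]-4,6,8-trimethylnona-2,7-dienamide | CC(C)=C[C@H](C)C[C@H](C)/C=C/C(=O)NC1=C[C@](O)(CCCCC=O)[C@@H](O)[C@H](Cl)C1=O | intermediate
20 | (2E,4S,6R)-N-[(3R)-5-chloro-3-hydroxy-6-oxo-3-(5-oxopentyl)cyclohexa-1,4-dien-1-yl]-4,6,8-trimethylnona-2,7-dienamide | CC(C)=C[C@H](C)C[C@H](C)/C=C/C(=O)NC1=C[C@](O)(CCCCC=O)C=C(Cl)C1=O | intermediate
21 | 5-[(1R)-3-chloro-1-hydroxy-4-oxo-5-{[(2E,4S,6R)-4,6,8-trimethylnona-2,7-dienoyl]amino}cyclohexa-2,5-dien-1-yl]pentanoic acid | CC(C)=C[C@H](C)C[C@H](C)/C=C/C(=O)NC1=C[C@](O)(CCCCC(=O)O)C=C(Cl)C1=O | target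

**Step count and risks**
Total steps: 13. Longest linear sequence: 12 (steps 1–6, then 8–13; step 7 is the side branch).

The three steps most likely to fail:

Step 10 (asymmetric epoxidation of an N-dienoyl monoketal; the known high selectivity of this phase-transfer epoxidation is for the N-Boc analogue). The fallback sets out from 8 and comes back at 14. Compound 8 is protected with Boc2O to give tert-butyl N-(2,5-dimethoxyphenyl)carbamate F1, which PhI(OAc)2 in methanol converts to tert-butyl N-(6,6-dimethoxy-3-oxocyclohexa-1,4-dien-1-yl)carbamate F2. The phase-transfer epoxidation is then run on this precedented substrate and the product recrystallised to give tert-butyl N-[(1R,6S)-2,2-dimethoxy-5-oxo-7-oxabicyclo[4.1.0]hept-3-en-3-yl]carbamate F3. Anhydrous TFA in CH2Cl2 removes the Boc group to give (1S,6R)-4-amino-5,5-dimethoxy-7-oxabicyclo[4.1.0]hept-3-en-2-one F4. In parallel, aldehyde 7 and phosphonoacetic acid 9 (Zn(OTf)2, TMEDA, DBU) give (2E,4S,6R)-4,6,8-trimethylnona-2,7-dienoic acid F5, which the neutral Ghosez reagent turns into (2E,4S,6R)-4,6,8-trimethylnona-2,7-dienoyl chloride F6. F4 is deprotonated with t-BuOLi at −78 °C and N-acylated with F6 to give 14.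

Step 11 (the amide N–H is deprotonated first, and the resulting vinylogous amidate deactivates the ketone towards an sp3 Grignard reagent). The fallback sets out from 14 and comes back at 17. The N–H of 14 is masked with Boc2O/DMAP to give tert-butyl N-[(1R,6S)-2,2-dimethoxy-5-oxo-7-oxabicyclo[4.1.0]hept-3-en-3-yl]-N-[(2E,4S,6R)-4,6,8-trimethylnona-2,7-dienoyl]carbamate F7, in which the ketone is fully electrophilic. Grignard reagent 16 (1.3 equiv, −78 °C) adds anti to the oxirane to give tert-butyl N-[(1R,5R,6S)-5-[4-(1,3-dioxolan-2-yl)butyl]-5-hydroxy-2,2-dimethoxy-7-oxabicyclo[4.1.0]hept-3-en-3-yl]-N-[(2E,4S,6R)-4,6,8-trimethylnona-2,7-dienoyl]carbamate F8. Mg(ClO4)2 in MeCN then removes the Boc group selectively from the N-acyl carbamate to give 17.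

Step 12 (three acid-driven events in one pot; water could compete with chloride, the dehydration could stall, or the tertiary allylic alcohol could ionise before the ketal is gone). The fallback sets out from 17 and comes back at 20, with each event run separately. Montmorillonite K10 in wet CH2Cl2 followed by PPTS in aqueous acetone gives isolated 18 with no chloride present. Anhydrous LiCl/AcOH in THF opens the oxirane to isolated 19. Because base alone would re-close the epoxide, the secondary hydroxyl is activated with MsCl/Et3N to give (1R,2R,6S)-6-chloro-2-hydroxy-5-oxo-2-(5-oxopentyl)-4-{[(2E,4S,6R)-4,6,8-trimethylnona-2,7-dienoyl]amino}cyclohex-3-en-1-yl methanesulfonate F9, which undergoes E1cB elimination with further Et3N to give 20.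

**Further compounds**
F1 | step 10 | tert-butyl N-(2,5-dimethoxyphenyl)carbamate | COc1ccc(OC)c(NC(=O)OC(C)(C)C)c1
F2 | step 10 | tert-butyl N-(6,6-dimethoxy-3-oxocyclohexa-1,4-dien-1-yl)carbamate | CC(C)(C)OC(=O)NC1=CC(=O)C=CC1(OC)OC
F3 | step 10 | tert-butyl N-[(1R,6S)-2,2-dimethoxy-5-oxo-7-oxabicyclo[4.1.0]hept-3-en-3-yl]carbamate | CC(C)(C)OC(=O)NC1=CC(=O)[C@H]2O[C@H]2C1(OC)OC
F4 | step 10 | (1S,6R)-4-amino-5,5-dimethoxy-7-oxabicyclo[4.1.0]hept-3-en-2-one | NC1=CC(=O)[C@H]2O[C@H]2C1(OC)OC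
F5 | step 10 | (2E,4S,6R)-4,6,8-trimethylnona-2,7-dienoic acid | CC(C)=C[C@H](C)C[C@H](C)/C=C/C(=O)O
F6 | step 10 | (2E,4S,6R)-4,6,8-trimethylnona-2,7-dienoyl chloride | CC(C)=C[C@H](C)C[C@H](C)/C=C/C(=O)Cl
F7 | step 11 | tert-butyl N-[(1R,6S)-2,2-dimethoxy-5-oxo-7-oxabicyclo[4.1.0]hept-3-en-3-yl]-N-[(2E,4S,6R)-4,6,8-trimethylnona-2,7-dienoyl]carbamate | CC(C)=C[C@H](C)C[C@H](C)/C=C/C(=O)N(C(=O)OC(C)(C)C)C1=CC(=O)[C@H]2O[C@H]2C1(OC)OC
F8 | step 11 | tert-butyl N-[(1R,5R,6S)-5-[4-(1,3-dioxolan-2-yl)butyl]-5-hydroxy-2,2-dimethoxy-7-oxabicyclo[4.1.0]hept-3-en-3-yl]-N-[(2E,4S,6R)-4,6,8-trimethylnona-2,7-dienoyl]carbamate | CC(C)=C[C@H](C)C[C@H](C)/C=C/C(=O)N(C(=O)OC(C)(C)C)C1=C[C@](O)(CCCCC3OCCO3)[C@H]2O[C@H]2C1(OC)OC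
F9 | step 12 | (1R,2R,6S)-6-chloro-2-hydroxy-5-oxo-2-(5-oxopentyl)-4-{[(2E,4S,6R)-4,6,8-trimethylnona-2,7-dienoyl]amino}cyclohex-3-en-1-yl methanesulfonate | CC(C)=C[C@H](C)C[C@H](C)/C=C/C(=O)NC1=C[C@](O)(CCCCC=O)[C@@H](OS(C)(=O)=O)[C@H](Cl)C1=O
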